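**Plan**

1. Retrosynthesis: remove the three acetates; open the butanolide at C17–C8 (reductive aldol of a C7 acrylate onto a C8 ketone masked as a dithiane); cut the ten-membered ring at C6–C7 (alkenyl iodide plus aldehyde) and the chain at C8–C9 (aldol); cut the six-membered ring at C10–C11; then C3–C4 (enolate alkylation) and C1–C15, C1–C10 (two Fráter–Seebach alkylations).
2. Forward: chain C20–C11–C12–C13–C14–C1–C2, then quaternary C1, then side chain C3–C6, then the six-membered ring (C1, C10, C11, C12, C13, C14), then the ten-membered ring (C1–C10), then the butanolide and the acetates.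
3. Enabling feature: C10 is α to C9, which can be held as an aldehyde, and C11 carries the exocyclic C20 methylene, which is what a terminal alkyne leaves after 6-exo-dig attack by an enol. The syn C2/C14 diol on either side of C1 allows a temporary acetonide whose chair dioxane, fused at C1–C14, forces the C9 group on C10 to be equatorial.
4. Stereochemistry: C14 by asymmetric hydrogenation; C1 by the second Fráter–Seebach alkylation; C2 and C7 by hydroxyl-directed syn reductions (from 14-OH and 9-OH); C10 by the locked chair (kinetically and by epimerization); C9 by Felkin–Anh addition; C8 and C17 in the ring-controlled reductive aldol.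

Key step: step 13

Remark: atom numbers are those of the briarane skeleton of the target (ten-membered ring C1–C10; six-membered ring C1, C10–C14; methyl C15 on C1, methyl C16 on C5, methylene C20 on C11; butanolide C7–O–C18(=O)–C17(C19)–C8). The alkyne is assumed to need its silyl cap through steps 1–8, so it is carried silylated until step 9.

**Route**

Step 1
Reactants: 1 methyl 3-oxobutanoate; 2 3-bromo-1-(trimethylsilyl)prop-1-yne
Product: 4 methyl 3-oxo-7-(trimethylsilyl)hept-6-ynoate, via acetoacetate dianion 3 (not isolated)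
Conditions: NaH, THF, 0 °C; n-BuLi, 0 °C; 2, 0 °C to rt; 1 M HCl
Reagents that add atoms: none
Why: Dianion alkylation of a β-keto ester takes place at the terminal (γ) carbon and joins C13 to C12, delivering C20–C11–C12–C13–C14–C1–C2 in one operation.

Step 2
Reactants: 4 methyl 3-oxo-7-(trimethylsilyl)hept-6-ynoate
Product: 5 methyl (3S)-3-hydroxy-7-(trimethylsilyl)hept-6-ynoate
Conditions: RuCl2[(S)-BINAP] (cat.), H2 (4 atm), MeOH, 50 °C
Reagents that add atoms: none
Why: Noyori asymmetric hydrogenation of a β-keto ester, in which the (S)-BINAP ruthenium chelate should deliver hydrogen to one ketone face and set C14 as the 3S carbinol while the remote silylated alkyne is not reduced.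

Step 3
Reactants: 5 methyl (3S)-3-hydroxy-7-(trimethylsilyl)hept-6-ynoate
Product: 7 methyl (2S,3S)-3-hydroxy-2-(prop-2-en-1-yl)-7-(trimethylsilyl)hept-6-ynoate, via dilithium alkoxide enolate 6 (not isolated)
Conditions: LiN(iPr)2 (2.2 equiv), THF, −78 to −20 °C; allyl bromide, −78 to 0 °C; H2O
Reagents that add atoms: allyl bromide (3-bromoprop-1-ene), C=CCBr
Why: Fráter–Seebach alkylation of the chelated dianion, which is attacked anti to the C13 chain and introduces the future C10–C9 unit; the C1 configuration formed here is erased in step 4.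

Step 4
Reactants: 7 methyl (2S,3S)-3-hydroxy-2-(prop-2-en-1-yl)-7-(trimethylsilyl)hept-6-ynoate
Product: 9 methyl (2R,3S)-3-hydroxy-2-methyl-2-(prop-2-en-1-yl)-7-(trimethylsilyl)hept-6-ynoate, via dilithium alkoxide enolate 8 (not isolated)
Conditions: LiN(iPr)2 (2.5 equiv), THF/DMPU, −78 to −10 °C; MeI, −78 to 0 °C; H2O
Reagents that add atoms: iodomethane, CI
Why: Second Fráter–Seebach alkylation, in which the methyl group (C15) again enters the chelated enolate anti to the C13 chain, so quaternary C1 is set relative to C14 with the allyl group cis to that chain.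

Step 5
Reactants: 9 methyl (2R,3S)-3-hydroxy-2-methyl-2-(prop-2-en-1-yl)-7-(trimethylsilyl)hept-6-ynoate
Product: 11 (3R,4S)-4-hydroxy-3-methyl-3-(prop-2-en-1-yl)-8-(trimethylsilyl)oct-7-yn-2-one, via dilithium silyl enolate 10 (not isolated)
Conditions: Me3SiCH2Li (3.5 equiv), pentane/THF, 0 °C to rt; then 1 M HCl, MeOH, 0 °C
Reagents that add atoms: (trimethylsilyl)methyllithium, [Li]C[Si](C)(C)C
Why: Ester to methyl ketone conversion, where the α-silyl ketone formed by single addition is enolized by excess reagent (no second addition) and acidic methanol then protodesilylates the α-carbon, which becomes C3, without touching the alkynyl silane.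

Step 6
Reactants: 12 prop-2-yn-1-ol
Product: 14 (2Z)-3-iodo-2-methylprop-2-en-1-ol, via alkenylmagnesium alkoxide 13 (not isolated)
Conditions: MeMgBr (2.5 equiv), CuI (10 mol %), THF, −10 °C to rt; then I2, −78 to 0 °C
Reagents that add atoms: methylmagnesium bromide, C[Mg]Br; iodine, II
Why: Alkoxide-directed, copper-catalysed anti-carbomagnesiation of the propargylic alcohol followed by iodinolysis with retention places iodine cis to the CH2OH group, which fixes the future C5=C6 geometry (C4 cis to C7).

Step 7
Reactants: 14 (2Z)-3-iodo-2-methylprop-2-en-1-ol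
Product: 15 (1Z)-3-bromo-1-iodo-2-methylprop-1-ene
Conditions: CBr4, PPh3, CH2Cl2, 0 °C
Reagents that add atoms: tetrabromomethane, BrC(Br)(Br)Br
Why: Appel bromination of a primary allylic alcohol proceeds by SN2 displacement and leaves the alkene geometry and the alkenyl iodide untouched.

Step 8
Reactants: 11 (3R,4S)-4-hydroxy-3-methyl-3-(prop-2-en-1-yl)-8-(trimethylsilyl)oct-7-yn-2-one; 15 (1Z)-3-bromo-1-iodo-2-methylprop-1-ene
Product: 17 (1Z,6R,7S)-7-hydroxy-1-iodo-2,6-dimethyl-6-(prop-2-en-1-yl)-11-(trimethylsilyl)undec-1-en-10-yn-5-one, via dilithium alkoxide enolate 16 (not isolated)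
Conditions: LiN(iPr)2 (2.2 equiv), THF, −78 °C; 15, DMPU, −78 to −40 °C; H2O
Reagents that add atoms: none
Why: Alkylation of the kinetic methyl ketone enolate (C3 is the only enolizable position because C1 is quaternary) with a reactive allylic bromide forms C3–C4, and the alkoxide enolate dianion cannot undergo retro-aldol cleavage.

Step 9
Reactants: 17 (1Z,6R,7S)-7-hydroxy-1-iodo-2,6-dimethyl-6-(prop-2-en-1-yl)-11-(trimethylsilyl)undec-1-en-10-yn-5-one
Product: 19 (1Z,5R,6R,7S)-1-iodo-2,6-dimethyl-6-(prop-2-en-1-yl)undec-1-en-10-yne-5,7-diol, via silylated syn-diol 18 (not isolated)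
Conditions: Et2BOMe, THF/MeOH (4:1), −78 °C; NaBH4; then K2CO3, MeOH, rt
Reagents that add atoms: none
Why: Narasaka–Prasad reduction, in which external hydride attacks the boron chelate of the β-hydroxy ketone axially and anti to the axial allyl group on C1 to give the 2,14-syn diol (2R); methanolic carbonate then cleaves the boronate and the alkynyl C–Si bond.

Step 10
Reactants: 19 (1Z,5R,6R,7S)-1-iodo-2,6-dimethyl-6-(prop-2-en-1-yl)undec-1-en-10-yne-5,7-diol
Product: 20 (4S,5R,6R)-4-(but-3-yn-1-yl)-6-[(3Z)-4-iodo-3-methylbut-3-en-1-yl]-2,2,5-trimethyl-5-(prop-2-en-1-yl)-1,3-dioxane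
Conditions: Me2C(OMe)2, PPTS, CH2Cl2, rt
Reagents that add atoms: 2,2-dimethoxypropane, COC(C)(C)OC
Why: Acid-catalysed transketalization gives the chair 1,3-dioxane of the syn diol with both chains equatorial and the allyl group on C1 axial; this temporary ring protects O2 and O14 and locks the conformation for step 13.

Step 11
Reactants: 20 the acetonide named in step 10
Product: 22 2-[(4S,5R,6R)-4-(but-3-yn-1-yl)-6-[(3Z)-4-iodo-3-methylbut-3-en-1-yl]-2,2,5-trimethyl-1,3-dioxan-5-yl]acetaldehyde, via vicinal diol 21 (not isolated)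
Conditions: OsO4 (2 mol %), NaIO4, 2,6-lutidine, dioxane/H2O (3:1), rt
Reagents that add atoms: osmium tetroxide, O=[Os](=O)(=O)=O (catalytic; its oxo groups are restored by sodium periodate, [Na+].[O-]I(=O)(=O)=O)
Why: Lemieux–Johnson cleavage, where osmylation should be fastest at the monosubstituted allyl alkene (the iodo-substituted trisubstituted alkene is electron-poor and hindered, the alkyne far slower) and periodate cleaves the diol to the C9 aldehyde.

Step 12
Reactants: 22 the C9 aldehyde named in step 11
Product: 23 silyl enol ether of 22 (tert-butyldimethylsilyl, C10=C9–OSi, mixture of E and Z isomers)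
Conditions: TBSOTf, Et3N, CH2Cl2, 0 °C to rt
Reagents that add atoms: tert-butyldimethylsilyl trifluoromethanesulfonate, CC(C)(C)[Si](C)(C)OS(=O)(=O)C(F)(F)F
Why: Soft enolization of the aldehyde with silyl triflate and amine makes C10 nucleophilic; the E/Z ratio is immaterial because both isomers should give the same product in step 13.

Step 13
Reactants: 23 silyl enol ether (E/Z mixture)
Product: 24 acetonide-locked bicyclic C9 aldehyde (six-membered ring C1, C10–C14 closed; C11=C20 methylene; C1, C2, C10, C14 as in the target)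
Conditions: (Ph3P)AuCl (5 mol %), AgBF4 (5 mol %), CH2Cl2, MeOH (2 equiv), rt; then DBU (cat.), CH2Cl2, rt
Reagents that add atoms: none
Why: Cationic monovalent gold binds the terminal alkyne and the enol ether carbon C10 attacks the internal carbon C11 anti to gold; methanol then removes the silyl group from the oxocarbenium ion and protonates the alkenyl–gold bond, releasing the C9 aldehyde and the C11=C20 methylene. The closest known reaction type is the gold-catalysed carbocyclization of silyl enol ethers onto alkynes (a Conia-ene-type closure), here in the 6-exo-dig mode that forms the six-membered ring C1, C10, C11, C12, C13, C14. The only new stereocentre, C10, is controlled by the acetonide: the syn-diol dioxane holds the butynyl arm equatorial and the enol ether arm axial on adjacent carbons, so the new ring is a cis-fused chair with O14 axial, and the C9 substituent can only take the equatorial site on C10 because the axial site would be 1,3-diaxial to O14. Both enol ether isomers should converge on this product, and because C10 is α to the aldehyde a trace of base on work-up returns any axial epimer to the same equatorial configuration, which is that of the target (C9 trans to C2). The step needs C-attack rather than O-attack, exo rather than endo closure and one C10 configuration; the soft silyl enol ether, the terminal alkyne (attack at the internal carbon) and the locked chair should secure these in turn.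

Step 14
Reactants: 24 acetonide-locked bicyclic C9 aldehyde; 25 ethyl 1,3-dithiane-2-carboxylate
Product: 27 β-hydroxy ester (C9 as the 9R carbinol bonded to dithiane carbon C8; C7 as the ethyl ester), via lithium enolate 26 (not isolated)
Conditions: 25, LiN(iPr)2, THF, −78 °C; then 24, −78 °C; H2O
Reagents that add atoms: none
Why: Aldol addition of the ester-stabilized dithiane anion to the aldehyde brings in C8 as a masked ketone and C7 as an ester, and Felkin–Anh attack anti to the quaternary C1 substituent on C10 (past the C10 hydrogen) sets C9 as 9R.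

Step 15
Reactants: 27 β-hydroxy ester
Product: 28 β-hydroxy aldehyde (C7 formyl on dithiane carbon C8)
Conditions: iBu2AlH (2.5 equiv), CH2Cl2, −78 °C; aq. KNaC4H4O6 (sodium potassium tartrate)
Reagents that add atoms: none
Why: Partial reduction of the α,α-dithio ester, whose tetrahedral aluminium hemiacetal is stable at −78 °C and collapses to the aldehyde only on work-up, while the alkenyl iodide and acetonide are inert.

Step 16
Reactants: 28 β-hydroxy aldehyde
Product: 29 ten-membered-ring 7,9-diol (ring C1–C10 closed at C6–C7; mixture of C7 epimers)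
Conditions: CrCl2 (10 equiv), NiCl2 (1 mol %), DMSO/THF (3:1), rt, 0.003 M; H2O
Reagents that add atoms: none
Why: Nozaki–Hiyama–Kishi macrocyclization, in which zerovalent nickel inserts into the alkenyl iodide and transmetalation to trivalent chromium gives an alkenyl nucleophile that adds to the C7 aldehyde with retention of the Z geometry and tolerates the free 9-OH; both C7 epimers are usable because C7 is reset in steps 17 and 18.

Step 17
Reactants: 29 ten-membered-ring 7,9-diol (C7 epimers)
Product: 30 ten-membered-ring β-hydroxy enone (C7 ketone conjugated with C5=C6; 9-OH free)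
Conditions: MnO2, CH2Cl2, rt
Reagents that add atoms: none
Why: MnO2 oxidizes only the allylic C7 alcohol, so both C7 epimers converge on one enone while the C9 carbinol and the dithiane are left alone.

Step 18
Reactants: 30 ten-membered-ring β-hydroxy enone
Product: 31 ten-membered-ring 7,9-syn diol (7S,9R)
Conditions: Et2BOMe, THF/MeOH (4:1), −78 °C; NaBH4; MeOH azeotrope
Reagents that add atoms: none
Why: Narasaka–Prasad reduction, where the boron chelate between 9-OH and the C7 ketone is reduced by external axial hydride to the 7,9-syn diol (the 7S configuration), and the β,β-disubstituted enone is reduced in the 1,2 sense.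

Step 19
Reactants: 31 ten-membered-ring 7,9-syn diol
Product: 32 7-O-acrylate (9-OH free)
Conditions: CH2=CHCOCl (1.05 equiv), iPr2NEt, CH2Cl2, −78 to −40 °C
Reagents that add atoms: acryloyl chloride (prop-2-enoyl chloride), C=CC(=O)Cl
Why: Selective acylation, since the allylic C7 hydroxyl next to an sp2 carbon is less hindered than the C9 hydroxyl wedged between the dithiane carbon and ring-fusion carbon C10, so one equivalent of acid chloride at low temperature should esterify O7 only.

Step 20
Reactants: 32 7-O-acrylate
Product: 33 C8 ketone (7-acryloyloxy, 9-hydroxy)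
Conditions: PhI(OCOCF3)2, NaHCO3, MeCN/H2O (9:1), 0 °C
Reagents that add atoms: water, O
Why: Oxidative hydrolysis of the dithiane by the hypervalent iodine reagent, which attacks sulfur faster than the alkenes, with bicarbonate buffering to spare the acetonide and the acrylate.

Step 21
Reactants: 33 C8 ketone
Product: 34 acetonide-protected butanolide (lactone C7–O–C18(=O)–C17–C8 closed; 8-OH and 9-OH free)
Conditions: [(Ph3P)CuH]6 (0.6 equiv), toluene/THF, −40 to 0 °C; AcOH
Reagents that add atoms: none
Why: Copper hydride reductive aldol cyclization (5-exo-trig): conjugate hydride addition to the acrylate gives a Z copper enolate that adds to the adjacent C8 ketone through a chelated Zimmerman–Traxler transition state; the ten-membered ring holds C6–C7–C8–C9 transoid so the tethered enolate reaches only the face that leaves 8-OH cis to C6, and the closed transition state places the C19 methyl cis to 8-OH and trans to C9.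

Step 22
Reactants: 34 acetonide-protected butanolide
Product: 35 2,8,9,14-tetraol (2,9,14-tri-de-O-acetyl target)
Conditions: PPTS, MeOH, 40 °C
Reagents that add atoms: none
Why: Acid-catalysed transketalization to methanol removes the temporary acetonide under conditions expected to be too mild to isomerize the exocyclic alkene or dehydrate the tertiary alcohol.

Step 23
Reactants: 35 2,8,9,14-tetraol
Product: 36 target CNP0187723.2 (2,9,14-triacetoxy-8-hydroxybriara-5Z,11(20)-dien-18,7-olide)
Conditions: Ac2O, pyridine, DMAP (cat.), CH2Cl2, rt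
Reagents that add atoms: acetic anhydride, CC(=O)OC(C)=O
Why: DMAP-catalysed acetylation should esterify the three secondary hydroxyls at C2, C9 and C14, while the tertiary 8-OH is too hindered to react.

**Compound list**

1 | methyl 3-oxobutanoate | CC(=O)CC(=O)OC | starting material
2 | 3-bromo-1-(trimethylsilyl)prop-1-yne | C[Si](C)(C)C#CCBr | starting material
3 | sodium lithium dianion of methyl 3-oxobutanoate (not isolated) | C=C([O-])C=C([O-])OC.[Na+].[Li+] | intermediate
4 | methyl 3-oxo-7-(trimethylsilyl)hept-6-ynoate | COC(=O)CC(=O)CCC#C[Si](C)(C)C | intermediate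
5 | methyl (3S)-3-hydroxy-7-(trimethylsilyl)hept-6-ynoate | C[Si](C)(C)C#CCC[C@H](O)CC(=O)OC | intermediate
6 | dilithium alkoxide enolate of 5 (not isolated) | C[Si](C)(C)C#CCC[C@H]([O-])C=C([O-])OC.[Li+].[Li+] | intermediate
7 | methyl (2S,3S)-3-hydroxy-2-(prop-2-en-1-yl)-7-(trimethylsilyl)hept-6-ynoate | C[Si](C)(C)C#CCC[C@H](O)[C@H](CC=C)C(=O)OC | intermediate
8 | dilithium alkoxide enolate of 7 (not isolated) | C[Si](C)(C)C#CCC[C@H]([O-])C(CC=C)=C([O-])OC.[Li+].[Li+] | intermediate
9 | methyl (2R,3S)-3-hydroxy-2-methyl-2-(prop-2-en-1-yl)-7-(trimethylsilyl)hept-6-ynoate | C[Si](C)(C)C#CCC[C@H](O)[C@@](C)(CC=C)C(=O)OC | intermediate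
10 | dilithium salt of the α-silyl ketone (C14 alkoxide and C2 enolate, not isolated) | C[Si](C)(C)C#CCC[C@H]([O-])[C@@](C)(CC=C)C([O-])=C[Si](C)(C)C.[Li+].[Li+] | intermediate
11 | (3R,4S)-4-hydroxy-3-methyl-3-(prop-2-en-1-yl)-8-(trimethylsilyl)oct-7-yn-2-one | C[Si](C)(C)C#CCC[C@H](O)[C@@](C)(CC=C)C(C)=O | intermediate
12 | prop-2-yn-1-ol | C#CCO | starting material
13 | (Z)-alkenylmagnesium bromide alkoxide from carbomagnesiation (magnesium cis to CH2O, not isolated) | Br[Mg]/C=C(/C)CO[Mg]Br | intermediate
14 | (2Z)-3-iodo-2-methylprop-2-en-1-ol | I/C=C(/C)CO | intermediate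
15 | (1Z)-3-bromo-1-iodo-2-methylprop-1-ene | I/C=C(/C)CBr | intermediate
16 | dilithium alkoxide enolate of 11 (not isolated) | C[Si](C)(C)C#CCC[C@H]([O-])[C@@](C)(CC=C)C([O-])=C.[Li+].[Li+] | intermediate
17 | (1Z,6R,7S)-7-hydroxy-1-iodo-2,6-dimethyl-6-(prop-2-en-1-yl)-11-(trimethylsilyl)undec-1-en-10-yn-5-one | C[Si](C)(C)C#CCC[C@H](O)[C@@](C)(CC=C)C(=O)CC/C(C)=C\I | intermediate
18 | (1Z,5R,6R,7S)-1-iodo-2,6-dimethyl-6-(prop-2-en-1-yl)-11-(trimethylsilyl)undec-1-en-10-yne-5,7-diol (not isolated) | C[Si](C)(C)C#CCC[C@H](O)[C@@](C)(CC=C)[C@H](O)CC/C(C)=C\I | intermediate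
19 | (1Z,5R,6R,7S)-1-iodo-2,6-dimethyl-6-(prop-2-en-1-yl)undec-1-en-10-yne-5,7-diol (C2/C14 syn diol) | C#CCC[C@H](O)[C@@](C)(CC=C)[C@H](O)CC/C(C)=C\I | intermediate
20 | (4S,5R,6R)-4-(but-3-yn-1-yl)-6-[(3Z)-4-iodo-3-methylbut-3-en-1-yl]-2,2,5-trimethyl-5-(prop-2-en-1-yl)-1,3-dioxane | C#CCC[C@@H]1OC(C)(C)O[C@H](CC/C(C)=C\I)[C@]1(C)CC=C | intermediate
21 | 3-[(4S,5R,6R)-4-(but-3-yn-1-yl)-6-[(3Z)-4-iodo-3-methylbut-3-en-1-yl]-2,2,5-trimethyl-1,3-dioxan-5-yl]propane-1,2-diol (both carbinol epimers, not isolated) | C#CCC[C@@H]1OC(C)(C)O[C@H](CC/C(C)=C\I)[C@]1(C)CC(O)CO | intermediate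
22 | 2-[(4S,5R,6R)-4-(but-3-yn-1-yl)-6-[(3Z)-4-iodo-3-methylbut-3-en-1-yl]-2,2,5-trimethyl-1,3-dioxan-5-yl]acetaldehyde | C#CCC[C@@H]1OC(C)(C)O[C@H](CC/C(C)=C\I)[C@]1(C)CC=O | intermediate
23 | tert-butyldimethylsilyl enol ether of 22 (C10=C9–OSi, E/Z mixture) | C#CCC[C@@H]1OC(C)(C)O[C@H](CC/C(C)=C\I)[C@]1(C)C=CO[Si](C)(C)C(C)(C)C | intermediate
24 | acetonide-locked bicyclic aldehyde: cis-fused hexahydro-4H-1,3-benzodioxine with the C9 formyl group equatorial on C10 (trans to C2), C11 methylidene, C15 methyl on C1 and the (3Z)-4-iodo-3-methylbut-3-en-1-yl chain on C2; C1, C2, C10, C14 as in the target | C=C1CC[C@@H]2OC(C)(C)O[C@H](CC/C(C)=C\I)[C@]2(C)[C@H]1C=O | intermediate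
25 | ethyl 1,3-dithiane-2-carboxylate | CCOC(=O)C1SCCCS1 | starting material
26 | lithium enolate of 25 (not isolated) | CCOC([O-])=C1SCCCS1.[Li+] | intermediate
27 | ethyl 2-[(R)-hydroxy(bicyclic core)methyl]-1,3-dithiane-2-carboxylate: 24 with C9 as the 9R carbinol bonded to dithiane carbon C8 and C7 as the ethyl ester | C=C1CC[C@@H]2OC(C)(C)O[C@H](CC/C(C)=C\I)[C@]2(C)[C@H]1[C@@H](O)C1(C(=O)OCC)SCCCS1 | intermediate
28 | the corresponding 1,3-dithiane-2-carbaldehyde (C7 formyl, 9R-OH free) | C=C1CC[C@@H]2OC(C)(C)O[C@H](CC/C(C)=C\I)[C@]2(C)[C@H]1[C@@H](O)C1(C=O)SCCCS1 | intermediate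
29 | tricyclic 7,9-diol: ten-membered ring C1–C10 with 5Z alkene, C8 spiro-1,3-dithiane, C2/C14 acetonide; both C7 epimers | C=C1CC[C@@H]2OC(C)(C)O[C@@H]3CC/C(C)=C\C(O)C4(SCCCS4)[C@H](O)[C@@H]1[C@]23C | intermediate
30 | the corresponding C7 ketone (5Z-en-7-one, 9R-OH) | C=C1CC[C@@H]2OC(C)(C)O[C@@H]3CC/C(C)=C\C(=O)C4(SCCCS4)[C@H](O)[C@@H]1[C@]23C | intermediate
31 | 7,9-syn diol (7S,9R), otherwise as 29 | C=C1CC[C@@H]2OC(C)(C)O[C@@H]3CC/C(C)=C\[C@H](O)C4(SCCCS4)[C@H](O)[C@@H]1[C@]23C | intermediate
32 | 7-O-acrylate (prop-2-enoate) of 31 | C=C1CC[C@@H]2OC(C)(C)O[C@@H]3CC/C(C)=C\[C@H](OC(=O)C=C)C4(SCCCS4)[C@H](O)[C@@H]1[C@]23C | intermediate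
33 | C8 ketone: 7-acryloyloxy-9-hydroxy-8-oxo ten-membered ring, C2/C14 acetonide | C=C1CC[C@@H]2OC(C)(C)O[C@@H]3CC/C(C)=C\[C@H](OC(=O)C=C)C(=O)[C@H](O)[C@@H]1[C@]23C | intermediate
34 | 2,14-O-isopropylidene-8,9-dihydroxybriara-5Z,11(20)-dien-18,7-olide (C7, C8, C9, C17 as in the target) | C=C1CC[C@@H]2OC(C)(C)O[C@@H]3CC/C(C)=C\[C@@H]4OC(=O)[C@H](C)[C@@]4(O)[C@H](O)[C@@H]1[C@]23C | intermediate
35 | 2,8,9,14-tetrahydroxybriara-5Z,11(20)-dien-18,7-olide | C=C1CC[C@H](O)[C@@]2(C)[C@H]1[C@@H](O)[C@@]1(O)[C@H](/C=C(/C)CC[C@H]2O)OC(=O)[C@@H]1C | intermediate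
36 | CNP0187723.2, 2,9,14-triacetoxy-8-hydroxybriara-5Z,11(20)-dien-18,7-olide | C=C1CC[C@H](OC(C)=O)[C@@]2(C)[C@H]1[C@@H](OC(C)=O)[C@@]1(O)[C@H](/C=C(/C)CC[C@H]2OC(C)=O)OC(=O)[C@@H]1C | target

**Count and risks**

Total steps: 23. Longest linear sequence: 21 steps (steps 1–5 and 8–23); steps 6 and 7 prepare the side-chain bromide.

Steps most likely to fail:

1. Step 13. The enol ether may lose its silyl group to the proton source, or an acetonide oxygen may capture the gold-activated alkyne, before the C10–C11 bond forms. The fallback sets out from 23 and returns at 24. Aprotic carbomercuration with HgCl2 and (Me3Si)2NH in CH2Cl2 should give the alkenylmercury chloride F1 (divalent mercury on C20, aldehyde already unmasked). Protodemercuration with aq. HCl and catalytic NaI in acetone at 0 °C then gives 24. Making the carbon–carbon bond in a stoichiometric step without a proton source, and doing the demetalation separately, removes the competition with protodesilylation.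

2. Step 16. Intermolecular coupling or protonolysis of the alkenylchromium may outrun closure of the strained ten-membered ring. The fallback sets out from 27 and returns at 30, bypassing 28 and 29. The ester is converted with Me(MeO)NH·HCl and i-PrMgCl into the N-methoxy-N-methyl amide F2. After deprotonation of the 9-OH, iodine–lithium exchange with t-BuLi in THF/Et2O at −100 °C under high dilution is followed by intramolecular acyl substitution, which gives the macrocyclic enone 30 directly. This replaces the chromium-mediated carbonyl addition with an anionic ring closure whose tetrahedral chelate prevents over-addition.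

3. Step 21. Copper hydride may reduce the C8 ketone directly, or the enolate may add with poor facial selectivity at C8 or C17. The fallback sets out from 31 and returns at 34. Acylation of O7 with 2-bromopropanoyl bromide gives the bromo ester F3, and PhI(OCOCF3)2 with NaHCO3 unmasks the ketone F4. SmI2 (2 equiv) in THF at −78 °C then effects an intramolecular Reformatsky reaction through a chelated trivalent samarium enolate to give 34. Any C17 epimer can be equilibrated with DBU towards the isomer with the methyl trans to C9.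

**Further compounds**

F1 | step 13 | alkenylmercury chloride of 24 (ClHg on C20, trans to C10) | Cl[Hg]/C=C1\CC[C@@H]2OC(C)(C)O[C@H](CC/C(C)=C\I)[C@]2(C)[C@H]1C=O
F2 | step 16 | N-methoxy-N-methyl amide of 27 (C7 amide on dithiane carbon C8) | C=C1CC[C@@H]2OC(C)(C)O[C@H](CC/C(C)=C\I)[C@]2(C)[C@H]1[C@@H](O)C1(C(=O)N(C)OC)SCCCS1
F3 | step 21 | 7-O-(2-bromopropanoate) of 31 (both bromide epimers) | C=C1CC[C@@H]2OC(C)(C)O[C@@H]3CC/C(C)=C\[C@H](OC(=O)C(C)Br)C4(SCCCS4)[C@H](O)[C@@H]1[C@]23C
F4 | step 21 | C8 ketone from F3 (7-(2-bromopropanoyloxy)-9-hydroxy-8-oxo) | C=C1CC[C@@H]2OC(C)(C)O[C@@H]3CC/C(C)=C\[C@H](OC(=O)C(C)Br)C(=O)[C@H](O)[C@@H]1[C@]23C
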